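## Structural features

The target is a bicyclo[5.3.0]decane in which a cyclopentane (C1–C5) and a cycloheptane (C5–C10 and C1) share the C1–C5 bond; C1 is an all-carbon quaternary centre bearing a methyl group (its face is called β) and C5 carries hydrogen on the opposite face (α), so the rings are trans-fused. Five of the six stereocentres form an unbroken run around the C7 ketone: the tertiary carbinol C4 (OH β, isopropyl α), the ring-fusion carbon C5 (H α), the acyloxy carbon C6 (O α), and beyond the carbonyl the tertiary carbinol C8 (CH3 β, OH α) and the secondary carbinol C9 (OH α); C1 closes the ring next to C5 and C10. The fragile sites are the α-acyloxy ketone at C6/C7 (epimerisable, base-labile), the tertiary α-ketol at C8 (acyloin shift), the tertiary C4 carbinol (acid-induced loss of water toward C5) and the phenolic ester; in addition C6–O is β to C4, so a C4 ketone is an elimination hazard once C6 is oxygenated. The real difficulty is the quaternary C1 at the junction of a seven-membered ring, the trans ring fusion, and four oxygen functions on C6–C9 with defined faces. The key step exploits the C7 carbonyl flanked by C6 and C8 inside the five-carbon run C5–C9, joined through the tether C2–C3–C4 to C1, which with C10 is a latent 1,1-disubstituted alkene. This is the imprint of a 1-silyloxy-1-alkenylcyclopropane (C5=C6–C7(OSi), ring methylenes C8 and C9) with a tethered alkene, whose rhodium-catalysed (5+2) cycloaddition forms C1–C5 and C9–C10 and closes both rings. Because C4 ends as a carbinol made from a ketone, it can carry a sacrificial silyloxy stereocentre that steers the cycloaddition and the later face selections.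

## Logic of the disconnections

**32 ⇒ 31 ⇒ 29 + 30.** The two acetal-type protecting groups are put back and the C6–O acyl bond is cut. The α-acyloxy ketone is the most base-sensitive part of the molecule and should never meet an enolate or an organometallic reagent. The cut removes the aromatic fragment and leaves a core in which C6–OH is the only acylable hydroxyl (C4–OH is tertiary, O8 and O9 are tied together). The forward steps must acylate a hindered α-ketol without epimerising C6 and must unmask with mild acid only.

**29 ⇒ 28 ⇒ 26 + 27.** The C4–isopropyl bond is cut. A tertiary carbinol is best made from its ketone, and a ketone at C4 makes any earlier stereocentre there disposable. Placing this cut after the C6 oxygenation leaves in 26 a silyl ether that shields the C7 carbonyl and is a poor leaving group. The forward addition must come from the α face, must choose C4 over C7, and must not enolise toward C5.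

**26 ⇒ 25 ⇒ 24 ⇒ 23 ⇒ 22.** The C6–O bond is cut (with the C4 oxidation-state and protecting-group changes). In 22 the C7 ketone can enolise only toward C6 because C8 is quaternary, so the oxygenation is regiospecific. This removes one stereocentre and one oxygen. It demands oxidation from the α face and two silyl groups of different lability (triethylsilyl on O4, tert-butyldimethylsilyl on O6).

**22 ⇒ 21 ⇒ 20.** The C5–H and C6–H bonds are cut, which restores a C5=C6 double bond. The cycloaddition can only give a cis junction, so C5 is passed through sp2 and reset. This removes the trans-fusion problem from the ring-forming step. It demands hydrogen delivery to the α face of C5.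

**20 ⇒ 19.** The C8–O and C9–O bonds are cut. A cis-diol maps onto an alkene, which removes two stereocentres at once. The forward step must select C8=C9 over C5=C6 and the α face.

**19 ⇒ 16 ⇒ 14.** The C8=C9 π bond and the C8–CH3 bond are cut. Both come from the α′ enolate of one enone, so no new functional group is needed. The demand is kinetic α′ deprotonation without γ deprotonation at C4.

**14 ⇒ 13.** The C5=C6 π bond is traced to the C6=C7 silyl enol ether. The enol ether left by the cycloaddition is regiodefined, so the enone can form in one place only. The demand is β-hydride elimination of H5 from a palladium enolate.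

**13 ⇒ 12.** C1–C5 and C9–C10 are cut and the C7–C9 bond of a cyclopropane is restored. Both rings, the quaternary C1 and the C7 oxygen then come from an open chain with a single stereocentre. The demand is insertion of a 1,1-disubstituted alkene and face selection by C4.

**12 ⇒ 11 ⇒ 10 ⇒ 9.** The O4–Si bond, the two alkene C–H bonds and the carbinol C4–H bond are cut. An (E)-allylic alcohol comes reliably from a propargylic alcohol, and that from an ynone by asymmetric transfer hydrogenation. The precursor is thereby reduced to an achiral ynone. The demands are E geometry and high enantiopurity. The robust silyl group sits on the cyclopropanol oxygen (later a stable enol ether) and the labile one on O4.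

**9 ⇒ 5 + 7; 7 ⇒ 6; 5 ⇒ 4 ⇒ 1 + 2.** The C4–C5 bond is cut (acetylide plus acylating agent), then the C6–C7 bond between alkyne and cyclopropane. The cyclopropanol carbon is taken from a cyclopropanone equivalent, which avoids a titanium-mediated cyclopropanation of a conjugated ester. This leads to three commercial pieces. The demands are mono-addition to the amide and an excess of the Grignard reagent in the cyclopropanone step.

## Other disconnections considered

Alternative 1: The cut is the C4–C5 bond, made on a six-membered stand-in for the large ring: the cis-fused enedione A1 is opened to the achiral cyclohexadienone aldehyde A2, whose quaternary carbon already carries the C1 methyl group and the C2–C3–C4 aldehyde arm. In the forward step a chiral triazolium salt is deprotonated to a carbene that adds to the formyl carbon C4 of A2; the resulting Breslow intermediate attacks the β-carbon C5 of one of the two mirror-related enone halves in a 5-exo sense, which closes the cyclopentanone and sets C1 and C5 together. In its favour, the step is organocatalytic, the absolute configuration comes from the catalyst acting on an achiral substrate, and C4 arrives as the ketone that the isopropyl addition needs, with no sacrificial stereocentre. Against it here, A1 is a bicyclo[4.3.0] system in which C8 is missing, so the seven-membered ring would need a regioselective one-carbon insertion between C7 and C9 that also brings in the C8 methyl group, C6, C8 and C9 would still have to be oxygenated, and the C4 and C7 ketones would have to be told apart. On structure the chosen plan is ahead, because 13 already holds the seven-membered ring with oxygen on C7. On mechanism both plans give a cis junction first; in A1, however, C5 lies α to the C4 ketone and could be equilibrated directly, and catalyst control on an achiral substrate is cleaner than induction relayed from C4 in 12, so on these two points the alternative is the better. On step economy the alternative reaches its key step sooner, which is also better, but the ring expansion and the re-oxygenation are expected to cost at least what is saved, so the totals are equal at best.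

Alternative 2: The cut is C7–C8 and C1–C10: the bicyclic diene ester A3 falls apart into the vinyldiazo ester A4 and the ketal-protected vinylcyclopentene A5. In the forward step a chiral dirhodium tetracarboxylate Rh2(O2CR*)4 decomposes A4 to a metal vinylcarbene, which adds across the terminal C6=C7 alkene of A5 (bonds C8–C7 and, for the moment, C8–C6); the cis-divinylcyclopropane so formed is not isolated but undergoes a Cope rearrangement in which C8–C6 breaks and C10–C1 forms, which delivers the cycloheptadiene with its quaternary C1. In its favour, the plan is convergent, the absolute configuration at C1 is set by the catalyst, and C4 is at the ketone level from the start, all three being points on which it is better than the chosen plan; the C5=C6 and C8=C9 alkenes of A3 sit where 19 has them, so the two plans are equal there. Against it here, C7 arrives as a methylene and needs a doubly allylic oxidation, the C8 substituent is an ester that must be reduced to a methyl group over several steps, the Cope step must build the quaternary C1 from a fully substituted alkene terminus through a boat transition state, and A4 is a thermally labile diazo compound. On structure the chosen plan delivers the C7 oxygen directly and needs only a one-step methylation at C8. On mechanism a carbene and sigmatropic cascade under catalyst control stands against a metallacycle pathway under substrate control. On step economy the fragment syntheses are short, but the redox corrections at C7 and C8 would make the total equal or longer.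

Alternative 3: The cut is C1–CH3 and C5–C6: the aldol adduct A6 is traced back to the 3-substituted cyclopentenone A7, methylmagnesium bromide A9 and the dithiane aldehyde A8, joined by the divalent copper salt Cu(OTf)2 A10 and a chiral N-heterocyclic carbene ligand as catalyst. In the forward step the chiral copper species formed from A10 transfers the methyl group of A9 to the β-carbon C1 of A7 in a 1,4 sense, and the magnesium enolate left behind is captured at C5 by the formyl carbon of A8, which becomes the carbinol C6. In its favour, three stereocentres (C1, C5 and C6) would be set in one operation, the trans C1/C5 relationship would come out directly without later correction, and C4, C6 and C7 would arrive at or near their final oxidation levels; on each of these points the alternative is better than the chosen plan. Against it here, the seven-membered ring is not formed and C8–C9 must be closed later by a medium-ring aldol-type reaction with C8 and C9 still to be controlled, A6 is a β-hydroxy ketone (C4/C6) prone to retro-aldol cleavage and dehydration, the enolate next to a quaternary carbon and the neopentyl-type aldehyde A8 make the trapping and its C6 selectivity uncertain, and asymmetric methyl addition that creates a quaternary centre on a cyclopentenone is a demanding case. On structure the chosen plan closes both rings at once. On mechanism the alternative sets one more stereocentre in its key step. On step economy the alternative starts shorter, but ring closure and the C8/C9 oxygenation would bring it to a comparable length with more open stereochemical questions.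

Key step: step 8

Convention: bicyclic compounds are named as bicyclo[5.3.0]decanes carrying the target's atom numbers (five-membered ring C1–C5, seven-membered ring C5–C10 and C1); β is the face of the C1 methyl group, α the other face.

Assumption: in the cycloaddition the C4 silyloxy group is taken to end on the exo face of the forming cyclopentane (cis to H5 and to the C1 methyl group), so that the (S)-carbinol leads to the natural C1 configuration; this sense remains to be confirmed.

## Steps

Step 1
Reactants: 1 (1-ethoxycyclopropoxy)trimethylsilane; 2 ethynylmagnesium bromide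
Product: 4 1-ethynylcyclopropan-1-ol, via 1-ethoxycyclopropan-1-ol 3 (not isolated)
Conditions: MeOH, rt, then concentrate; 2 (2.5 equiv), THF, 0 °C → reflux; aq. NH4Cl
Reagents that add atoms: none
Why: Methanolysis frees the hemiketal; the first equivalent of the Grignard reagent deprotonates it, the magnesium alkoxide collapses to cyclopropanone, and the second equivalent adds (Grignard 1,2-addition to a cyclopropanone equivalent).

Step 2
Reactants: 4 1-ethynylcyclopropan-1-ol
Product: 5 tert-butyl[(1-ethynylcyclopropyl)oxy]dimethylsilane
Conditions: TBSOTf, 2,6-lutidine, CH2Cl2, −78 → 0 °C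
Reagents that add atoms: tert-butyldimethylsilyl trifluoromethanesulfonate, CC(C)(C)[Si](C)(C)OS(=O)(=O)C(F)(F)F
Why: Silylation of a tertiary cyclopropanol with a silyl triflate and a hindered base; the tert-butyldimethylsilyl group is chosen because it later becomes an enol ether that must survive heating and chromatography.

Step 3
Reactants: 6 4-methylpent-4-enoic acid
Product: 7 N-methoxy-N,4-dimethylpent-4-enamide
Conditions: MeNH(OMe)·HCl, EDC·HCl, iPr2NEt, CH2Cl2, 0 °C → rt
Reagents that add atoms: N,O-dimethylhydroxylamine hydrochloride, CNOC.Cl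
Why: Carbodiimide amide coupling to the Weinreb amide; the isolated alkene is inert.

Step 4
Reactants: 5 tert-butyl[(1-ethynylcyclopropyl)oxy]dimethylsilane; 7 N-methoxy-N,4-dimethylpent-4-enamide
Product: 9 1-[1-(tert-butyldimethylsilyloxy)cyclopropyl]-6-methylhept-6-en-1-yn-3-one, via lithium acetylide 8 (not isolated)
Conditions: nBuLi, THF, −78 °C; 7, −78 → 0 °C; aq. NH4Cl
Reagents that add atoms: none
Why: Weinreb ketone synthesis; the chelated tetrahedral adduct of the acetylide resists a second addition and releases the ynone on work-up, forming C4–C5.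

Step 5
Reactants: 9 1-[1-(tert-butyldimethylsilyloxy)cyclopropyl]-6-methylhept-6-en-1-yn-3-one
Product: 10 (3S)-1-[1-(tert-butyldimethylsilyloxy)cyclopropyl]-6-methylhept-6-en-1-yn-3-ol
Conditions: Ru[(S,S)-TsDPEN](p-cymene) (1 mol %), iPrOH, rt
Reagents that add atoms: none
Why: Noyori asymmetric transfer hydrogenation of an alkynyl ketone; the alkynyl group takes the place of the aryl group in the bifunctional hydride-transfer transition state, so the (S,S)-ligand should give the (S)-carbinol at C4, and the antipodal catalyst gives the other enantiomer if needed.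

Step 6
Reactants: 10 (3S)-1-[1-(tert-butyldimethylsilyloxy)cyclopropyl]-6-methylhept-6-en-1-yn-3-ol
Product: 11 (3S,1E)-1-[1-(tert-butyldimethylsilyloxy)cyclopropyl]-6-methylhepta-1,6-dien-3-ol
Conditions: NaAlH2(OCH2CH2OMe)2, THF, 0 °C → rt; aq. potassium sodium tartrate
Reagents that add atoms: none
Why: Hydroxyl-directed trans-hydroalumination of a propargylic alcohol followed by protonolysis gives the (E)-allylic alcohol; the silyl ether on the cyclopropane is a poor leaving group, so elimination to an allene is not expected at this temperature.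

Step 7
Reactants: 11 (3S,1E)-1-[1-(tert-butyldimethylsilyloxy)cyclopropyl]-6-methylhepta-1,6-dien-3-ol
Product: 12 (E)-1-(tert-butyldimethylsilyloxy)-1-[(3S)-6-methyl-3-(triethylsilyloxy)hepta-1,6-dien-1-yl]cyclopropane
Conditions: Et3SiCl, imidazole, DMAP (cat.), CH2Cl2, 0 °C → rt
Reagents that add atoms: chlorotriethylsilane, CC[Si](Cl)(CC)CC
Why: Standard silylation of a secondary allylic alcohol; triethylsilyl is bulky enough to steer the cycloaddition yet removable later in the presence of tert-butyldimethylsilyl ethers.

Step 8
Reactants: 12 (E)-1-(tert-butyldimethylsilyloxy)-1-[(3S)-6-methyl-3-(triethylsilyloxy)hepta-1,6-dien-1-yl]cyclopropane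
Product: 13 7-(tert-butyldimethylsilyloxy)-1β-methyl-4β-(triethylsilyloxy)-5βH-bicyclo[5.3.0]dec-6-ene (cis-fused)
Conditions: [Rh(CO)2Cl]2 (5 mol %), PhMe (0.02 M), 100 °C
Reagents that add atoms: none
Why: Monovalent rhodium binds the alkenylcyclopropane and cleaves the strained C7–C9 bond, helped by the silyloxy donor on C7, to give a six-membered σ-alkyl,π-allyl metallacycle of trivalent rhodium. The tethered alkene then inserts into the rhodium–C5 bond, which forms C1–C5 and closes the five-membered ring in a 5-exo mode (the three-carbon tether cannot reach an endo mode) and leaves rhodium on C10 in an eight-membered metallacycle. Reductive elimination between two sp3 carbons forms C9–C10, closes the seven-membered ring and returns monovalent rhodium, the former allyl unit emerging as the C6=C7 silyl enol ether. The closest known reaction type is the [Rh(CO)2Cl]2-catalysed intramolecular (5+2) cycloaddition of alkene-tethered 1-silyloxy-1-vinylcyclopropanes to cis-fused bicyclo[5.3.0]decenes, where 1,1-disubstituted alkenes are the demanding but documented case. C5 is set cis to the C1 methyl group because both new bonds form on one alkene face and the short tether allows only a cis-fused insertion transition state. C1 is set by the C4 stereocentre: the triethylsilyloxy group should take the exo, pseudo-equatorial position of the forming cyclopentane, anti to the C5–C6 bond, which exposes one alkene face and places OSiEt3 cis to H5 and to the C1 methyl group. The step needs insertion to outrun β-hydride elimination and cyclopropane isomerisation and needs high 1,2-induction; the oxygen donor on the cyclopropane, the E geometry, high dilution and the size of the C4 silyl ether are what should secure this.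

Step 9
Reactants: 13 7-(tert-butyldimethylsilyloxy)-1β-methyl-4β-(triethylsilyloxy)-5βH-bicyclo[5.3.0]dec-6-ene
Product: 14 1β-methyl-4β-(triethylsilyloxy)bicyclo[5.3.0]dec-5-en-7-one
Conditions: Pd(OAc)2 (1.1 equiv), MeCN, rt → 40 °C
Reagents that add atoms: none
Why: Saegusa oxidation: divalent palladium attacks C6 of the silyl enol ether and the only β-hydrogen, H5, is eliminated, giving the C5=C6 enone and deliberately erasing the cis C5 centre.

Step 10
Reactants: 14 1β-methyl-4β-(triethylsilyloxy)bicyclo[5.3.0]dec-5-en-7-one
Product: 16 1β,8-dimethyl-4β-(triethylsilyloxy)bicyclo[5.3.0]dec-5-en-7-one (C8 epimers), via lithium dienolate 15 (not isolated)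
Conditions: LiN(iPr)2, THF, −78 °C; MeI, −78 → −30 °C
Reagents that add atoms: iodomethane, CI
Why: Kinetic α′ deprotonation of an enone gives the cross-conjugated dienolate, which is C-methylated at C8 (enolate alkylation); the C8 configuration is irrelevant because C8 becomes sp2 in the next step.

Step 11
Reactants: 16 1β,8-dimethyl-4β-(triethylsilyloxy)bicyclo[5.3.0]dec-5-en-7-one
Product: 19 1β,8-dimethyl-4β-(triethylsilyloxy)bicyclo[5.3.0]deca-5,8-dien-7-one, via lithium dienolate 17 (not isolated), via trimethylsilyl dienol ether 18 (not isolated)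
Conditions: LiN(iPr)2, THF, −78 °C; Me3SiCl; then Pd(OAc)2 (1.1 equiv), MeCN, rt
Reagents that add atoms: none
Why: Second Saegusa oxidation through the α′ silyl dienol ether; β-hydride elimination toward the ring carbon C9 should give the conjugated endocyclic C8=C9 enone, and the quaternary C1 rules out aromatisation.

Step 12
Reactants: 19 1β,8-dimethyl-4β-(triethylsilyloxy)bicyclo[5.3.0]deca-5,8-dien-7-one
Product: 20 8α,9α-dihydroxy-1β,8β-dimethyl-4β-(triethylsilyloxy)bicyclo[5.3.0]dec-5-en-7-one
Conditions: OsO4 (5 mol %), NMO, acetone/H2O (4:1), rt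
Reagents that add atoms: osmium tetroxide, O=[Os](=O)(=O)=O; 4-methylmorpholine N-oxide, C[N+]1([O-])CCOCC1; water, O
Why: Upjohn syn-dihydroxylation; OsO4 should choose C8=C9 because the β-carbon of C5=C6 is wedged between quaternary C1 and the silyloxy-bearing C4, and it should add to the α face because the C1 configuration holds C10 below and C1 with its methyl above the C8=C9 plane, which sets C8 (OH α, CH3 β) and C9 (OH α).

Step 13
Reactants: 20 8α,9α-dihydroxy-1β,8β-dimethyl-4β-(triethylsilyloxy)bicyclo[5.3.0]dec-5-en-7-one
Product: 21 8α,9α-dihydroxy-1β,8β-dimethyl-4β-(triethylsilyloxy)-5αH-bicyclo[5.3.0]decan-7-one (trans-fused)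
Conditions: H2 (1 atm), 10% Pd/C, EtOAc, rt
Reagents that add atoms: none
Why: Heterogeneous syn-hydrogenation of the enone; hydrogen should reach C5 and C6 from the α face because the β face of C5 is flanked by the C1 methyl and C4 triethylsilyloxy groups while the α face carries only hydrogens and two hydroxyls that can anchor to the surface, which sets H5 α and the trans ring fusion.

Step 14
Reactants: 21 8α,9α-dihydroxy-1β,8β-dimethyl-4β-(triethylsilyloxy)-5αH-bicyclo[5.3.0]decan-7-one
Product: 22 8α,9α-(isopropylidenedioxy)-1β,8β-dimethyl-4β-(triethylsilyloxy)-5αH-bicyclo[5.3.0]decan-7-one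
Conditions: 2-methoxypropene, PPTS (cat.), CH2Cl2, 0 °C
Reagents that add atoms: 2-methoxypropene, C=C(C)OC
Why: Acetonide formation on a cis-1,2-diol by transacetalisation under acid mild enough to spare the triethylsilyl ether; it distinguishes O9 from the later C6 hydroxyl.

Step 15
Reactants: 22 8α,9α-(isopropylidenedioxy)-1β,8β-dimethyl-4β-(triethylsilyloxy)-5αH-bicyclo[5.3.0]decan-7-one
Product: 23 7-(tert-butyldimethylsilyloxy)-8α,9α-(isopropylidenedioxy)-1β,8β-dimethyl-4β-(triethylsilyloxy)-5αH-bicyclo[5.3.0]dec-6-ene
Conditions: TBSOTf, Et3N, CH2Cl2, −78 → 0 °C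
Reagents that add atoms: tert-butyldimethylsilyl trifluoromethanesulfonate, CC(C)(C)[Si](C)(C)OS(=O)(=O)C(F)(F)F
Why: Soft enolisation to a silyl enol ether; it is regiospecific because C8 is quaternary and C6 is the only enolisable position.

Step 16
Reactants: 23 7-(tert-butyldimethylsilyloxy)-8α,9α-(isopropylidenedioxy)-1β,8β-dimethyl-4β-(triethylsilyloxy)-5αH-bicyclo[5.3.0]dec-6-ene
Product: 24 6α-(tert-butyldimethylsilyloxy)-8α,9α-(isopropylidenedioxy)-1β,8β-dimethyl-4β-(triethylsilyloxy)-5αH-bicyclo[5.3.0]decan-7-one
Conditions: mCPBA, NaHCO3, CH2Cl2, −20 °C → rt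
Reagents that add atoms: 3-chloroperoxybenzoic acid, OOC(=O)c1cccc(Cl)c1
Why: Rubottom oxidation: the enol ether should be epoxidised on the α face (the β face of C6 is crowded by the C4 triethylsilyloxy group, the axial C1 methyl and the C8 methyl, against only the acetonide oxygen on the α side), and ring opening with 1,4-silyl shift delivers the α-silyloxy ketone, setting C6 with its oxygen already protected.

Step 17
Reactants: 24 6α-(tert-butyldimethylsilyloxy)-8α,9α-(isopropylidenedioxy)-1β,8β-dimethyl-4β-(triethylsilyloxy)-5αH-bicyclo[5.3.0]decan-7-one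
Product: 25 6α-(tert-butyldimethylsilyloxy)-4β-hydroxy-8α,9α-(isopropylidenedioxy)-1β,8β-dimethyl-5αH-bicyclo[5.3.0]decan-7-one
Conditions: HF·pyridine, pyridine, THF, 0 °C
Reagents that add atoms: none
Why: Selective desilylation: a triethylsilyl ether is cleaved much faster than a tert-butyldimethylsilyl ether by buffered fluoride, and the acetonide is inert.

Step 18
Reactants: 25 6α-(tert-butyldimethylsilyloxy)-4β-hydroxy-8α,9α-(isopropylidenedioxy)-1β,8β-dimethyl-5αH-bicyclo[5.3.0]decan-7-one
Product: 26 6α-(tert-butyldimethylsilyloxy)-8α,9α-(isopropylidenedioxy)-1β,8β-dimethyl-5αH-bicyclo[5.3.0]decane-4,7-dione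
Conditions: Dess–Martin periodinane, NaHCO3, CH2Cl2, rt
Reagents that add atoms: none
Why: Dess–Martin oxidation of a secondary alcohol under buffered, non-basic conditions, so that C5 is not enolised and the β-silyloxy group at C6 is not eliminated.

Step 19
Reactants: 26 6α-(tert-butyldimethylsilyloxy)-8α,9α-(isopropylidenedioxy)-1β,8β-dimethyl-5αH-bicyclo[5.3.0]decane-4,7-dione; 27 isopropylmagnesium chloride
Product: 28 6α-(tert-butyldimethylsilyloxy)-4β-hydroxy-4α-isopropyl-8α,9α-(isopropylidenedioxy)-1β,8β-dimethyl-5αH-bicyclo[5.3.0]decan-7-one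
Conditions: CeCl3 (anhydrous), 27, THF, −78 °C; aq. NH4Cl
Reagents that add atoms: none
Why: 1,2-Addition of the weakly basic organocerium reagent iPrCeCl2 to the cyclopentanone; it should approach C4 from the α face past H5, since the β face is flanked by the C5–C6 bond with its silyloxy group and by the C1 methyl, which sets C4 (isopropyl α, OH β), while the C7 carbonyl is shielded by quaternary C8 and the C6 silyl ether.

Step 20
Reactants: 28 6α-(tert-butyldimethylsilyloxy)-4β-hydroxy-4α-isopropyl-8α,9α-(isopropylidenedioxy)-1β,8β-dimethyl-5αH-bicyclo[5.3.0]decan-7-one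
Product: 29 4β,6α-dihydroxy-4α-isopropyl-8α,9α-(isopropylidenedioxy)-1β,8β-dimethyl-5αH-bicyclo[5.3.0]decan-7-one
Conditions: Bu4NF, AcOH, THF, 0 °C → rt
Reagents that add atoms: none
Why: Fluoride desilylation buffered with acetic acid, so that the liberated α-ketol is neither epimerised at C6 nor rearranged.

Step 21
Reactants: 29 4β,6α-dihydroxy-4α-isopropyl-8α,9α-(isopropylidenedioxy)-1β,8β-dimethyl-5αH-bicyclo[5.3.0]decan-7-one; 30 4-(methoxymethoxy)benzoic acid
Product: 31 4β-hydroxy-4α-isopropyl-8α,9α-(isopropylidenedioxy)-1β,8β-dimethyl-7-oxo-5αH-bicyclo[5.3.0]decan-6α-yl 4-(methoxymethoxy)benzoate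
Conditions: EDC·HCl, DMAP, CH2Cl2, rt
Reagents that add atoms: none
Why: Steglich esterification; only the secondary C6 hydroxyl can be acylated because C4–OH is tertiary and O8/O9 are in the acetonide.

Step 22
Reactants: 31 4β-hydroxy-4α-isopropyl-8α,9α-(isopropylidenedioxy)-1β,8β-dimethyl-7-oxo-5αH-bicyclo[5.3.0]decan-6α-yl 4-(methoxymethoxy)benzoate
Product: 32 (3R,3aS,4R,6S,7S,8aR)-3,6,7-trihydroxy-6,8a-dimethyl-5-oxo-3-(propan-2-yl)decahydroazulen-4-yl 4-hydroxybenzoate (CNP0241001.1)
Conditions: 2 M aq. HCl/THF (1:1), rt → 40 °C
Reagents that add atoms: none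
Why: Acid-catalysed acetal hydrolysis removes the acetonide and the aryl methoxymethyl ether in one operation; no stereocentre is touched and the aryl ester is stable to dilute aqueous acid.

## Compound list

1 | (1-ethoxycyclopropoxy)trimethylsilane | CCOC1(O[Si](C)(C)C)CC1 | starting material
2 | ethynylmagnesium bromide | C#C[Mg]Br | starting material
3 | 1-ethoxycyclopropan-1-ol (not isolated) | CCOC1(O)CC1 | intermediate
4 | 1-ethynylcyclopropan-1-ol | C#CC1(O)CC1 | intermediate
5 | tert-butyl[(1-ethynylcyclopropyl)oxy]dimethylsilane | C#CC1(O[Si](C)(C)C(C)(C)C)CC1 | intermediate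
6 | 4-methylpent-4-enoic acid | C=C(C)CCC(=O)O | starting material
7 | N-methoxy-N,4-dimethylpent-4-enamide | C=C(C)CCC(=O)N(C)OC | intermediate
8 | lithium acetylide of 5 (not isolated) | [Li]C#CC1(O[Si](C)(C)C(C)(C)C)CC1 | intermediate
9 | 1-[1-(tert-butyldimethylsilyloxy)cyclopropyl]-6-methylhept-6-en-1-yn-3-one | C=C(C)CCC(=O)C#CC1(O[Si](C)(C)C(C)(C)C)CC1 | intermediate
10 | (3S)-1-[1-(tert-butyldimethylsilyloxy)cyclopropyl]-6-methylhept-6-en-1-yn-3-ol | C=C(C)CC[C@H](O)C#CC1(O[Si](C)(C)C(C)(C)C)CC1 | intermediate
11 | (3S,1E)-1-[1-(tert-butyldimethylsilyloxy)cyclopropyl]-6-methylhepta-1,6-dien-3-ol | C=C(C)CC[C@H](O)/C=C/C1(O[Si](C)(C)C(C)(C)C)CC1 | intermediate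
12 | (E)-1-(tert-butyldimethylsilyloxy)-1-[(3S)-6-methyl-3-(triethylsilyloxy)hepta-1,6-dien-1-yl]cyclopropane | C=C(C)CC[C@H](O[Si](CC)(CC)CC)/C=C/C1(O[Si](C)(C)C(C)(C)C)CC1 | intermediate
13 | 7-(tert-butyldimethylsilyloxy)-1β-methyl-4β-(triethylsilyloxy)-5βH-bicyclo[5.3.0]dec-6-ene (cis-fused) | CC[Si](CC)(CC)O[C@H]1CC[C@]2(C)CCCC(O[Si](C)(C)C(C)(C)C)=C[C@@H]21 | intermediate
14 | 1β-methyl-4β-(triethylsilyloxy)bicyclo[5.3.0]dec-5-en-7-one | CC[Si](CC)(CC)O[C@H]1CC[C@]2(C)CCCC(=O)C=C21 | intermediate
15 | lithium dienolate of 14, O–Li on C7, C5=C6 and C7=C8 (not isolated) | CC[Si](CC)(CC)O[C@H]1CC[C@]2(C)CCC=C(O[Li])C=C21 | intermediate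
16 | 1β,8-dimethyl-4β-(triethylsilyloxy)bicyclo[5.3.0]dec-5-en-7-one (C8 epimers) | CC[Si](CC)(CC)O[C@H]1CC[C@]2(C)CCC(C)C(=O)C=C21 | intermediate
17 | lithium dienolate of 16, O–Li on C7, C5=C6 and C7=C8 (not isolated) | CC[Si](CC)(CC)O[C@H]1CC[C@]2(C)CCC(C)=C(O[Li])C=C21 | intermediate
18 | 1β,8-dimethyl-4β-(triethylsilyloxy)-7-(trimethylsilyloxy)bicyclo[5.3.0]deca-5,7-diene (not isolated) | CC[Si](CC)(CC)O[C@H]1CC[C@]2(C)CCC(C)=C(O[Si](C)(C)C)C=C21 | intermediate
19 | 1β,8-dimethyl-4β-(triethylsilyloxy)bicyclo[5.3.0]deca-5,8-dien-7-one | CC[Si](CC)(CC)O[C@H]1CC[C@]2(C)CC=C(C)C(=O)C=C21 | intermediate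
20 | 8α,9α-dihydroxy-1β,8β-dimethyl-4β-(triethylsilyloxy)bicyclo[5.3.0]dec-5-en-7-one | CC[Si](CC)(CC)O[C@H]1CC[C@]2(C)C[C@H](O)[C@](C)(O)C(=O)C=C21 | intermediate
21 | 8α,9α-dihydroxy-1β,8β-dimethyl-4β-(triethylsilyloxy)-5αH-bicyclo[5.3.0]decan-7-one (trans-fused) | CC[Si](CC)(CC)O[C@H]1CC[C@]2(C)C[C@H](O)[C@](C)(O)C(=O)C[C@H]21 | intermediate
22 | 8α,9α-(isopropylidenedioxy)-1β,8β-dimethyl-4β-(triethylsilyloxy)-5αH-bicyclo[5.3.0]decan-7-one | CC[Si](CC)(CC)O[C@H]1CC[C@]2(C)C[C@@H]3OC(C)(C)O[C@]3(C)C(=O)C[C@H]21 | intermediate
23 | 7-(tert-butyldimethylsilyloxy)-8α,9α-(isopropylidenedioxy)-1β,8β-dimethyl-4β-(triethylsilyloxy)-5αH-bicyclo[5.3.0]dec-6-ene | CC[Si](CC)(CC)O[C@H]1CC[C@]2(C)C[C@@H]3OC(C)(C)O[C@]3(C)C(O[Si](C)(C)C(C)(C)C)=C[C@H]21 | intermediate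
24 | 6α-(tert-butyldimethylsilyloxy)-8α,9α-(isopropylidenedioxy)-1β,8β-dimethyl-4β-(triethylsilyloxy)-5αH-bicyclo[5.3.0]decan-7-one | CC[Si](CC)(CC)O[C@H]1CC[C@]2(C)C[C@@H]3OC(C)(C)O[C@]3(C)C(=O)[C@H](O[Si](C)(C)C(C)(C)C)[C@H]21 | intermediate
25 | 6α-(tert-butyldimethylsilyloxy)-4β-hydroxy-8α,9α-(isopropylidenedioxy)-1β,8β-dimethyl-5αH-bicyclo[5.3.0]decan-7-one | O[C@H]1CC[C@]2(C)C[C@@H]3OC(C)(C)O[C@]3(C)C(=O)[C@H](O[Si](C)(C)C(C)(C)C)[C@H]21 | intermediate
26 | 6α-(tert-butyldimethylsilyloxy)-8α,9α-(isopropylidenedioxy)-1β,8β-dimethyl-5αH-bicyclo[5.3.0]decane-4,7-dione | O=C1CC[C@]2(C)C[C@@H]3OC(C)(C)O[C@]3(C)C(=O)[C@H](O[Si](C)(C)C(C)(C)C)[C@H]21 | intermediate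
27 | isopropylmagnesium chloride | CC(C)[Mg]Cl | starting material
28 | 6α-(tert-butyldimethylsilyloxy)-4β-hydroxy-4α-isopropyl-8α,9α-(isopropylidenedioxy)-1β,8β-dimethyl-5αH-bicyclo[5.3.0]decan-7-one | CC(C)[C@]1(O)CC[C@]2(C)C[C@@H]3OC(C)(C)O[C@]3(C)C(=O)[C@H](O[Si](C)(C)C(C)(C)C)[C@H]21 | intermediate
29 | 4β,6α-dihydroxy-4α-isopropyl-8α,9α-(isopropylidenedioxy)-1β,8β-dimethyl-5αH-bicyclo[5.3.0]decan-7-one | CC(C)[C@]1(O)CC[C@]2(C)C[C@@H]3OC(C)(C)O[C@]3(C)C(=O)[C@H](O)[C@H]21 | intermediate
30 | 4-(methoxymethoxy)benzoic acid | COCOc1ccc(cc1)C(=O)O | starting material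
31 | 4β-hydroxy-4α-isopropyl-8α,9α-(isopropylidenedioxy)-1β,8β-dimethyl-7-oxo-5αH-bicyclo[5.3.0]decan-6α-yl 4-(methoxymethoxy)benzoate | CC(C)[C@]1(O)CC[C@]2(C)C[C@@H]3OC(C)(C)O[C@]3(C)C(=O)[C@H](OC(=O)c4ccc(OCOC)cc4)[C@H]21 | intermediate
32 | (3R,3aS,4R,6S,7S,8aR)-3,6,7-trihydroxy-6,8a-dimethyl-5-oxo-3-(propan-2-yl)decahydroazulen-4-yl 4-hydroxybenzoate | CC(C)[C@]1(O)CC[C@]2(C)C[C@H](O)[C@](C)(O)C(=O)[C@H](OC(=O)c3ccc(O)cc3)[C@H]21 | target

## Step count and least certain steps

Total step count: 22. Longest linear sequence: 21 steps (steps 1, 2 and 4–22, from 1 to 32); step 3 is a one-step branch.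

**Step 8 (key step).** The most likely failure is alkene-face selection that is weaker than, or opposite to, the assumed exo placement of the C4 silyloxy group. Because C4 is later oxidised, this would erode or invert the absolute configuration at C1 and C5. Slow insertion of the 1,1-disubstituted alkene, letting cyclopropane isomerisation compete, is the second concern. The fallback changes the source of the C1 configuration: it sets out from 9 and comes back at 14. 9 would be reduced with the antipodal catalyst Ru[(R,R)-TsDPEN](p-cymene) to the (3R)-propargylic alcohol F1, taken with NaAlH2(OCH2CH2OMe)2 to the (3R,1E)-allylic alcohol F2, and silylated to the (3R)-bis-silyl ether F3. Cycloaddition would then give the 4α-triethylsilyloxy cycloadduct F4 with the natural C1 configuration. Pd(OAc)2 would give the 4α-triethylsilyloxy enone F5 and HF·pyridine the 4α-hydroxy enone F6. Mitsunobu inversion with 4-nitrobenzoic acid (PPh3, DIAD) would give the 4β-(4-nitrobenzoyloxy) enone F7, K2CO3/MeOH the 4β-hydroxy enone F8, and Et3SiCl/imidazole would return 14.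

**Step 12.** What may go wrong is competing osmylation of C5=C6 or attack on the β face of C8=C9 in the flexible cross-conjugated dienone. The fallback moves the dihydroxylation to a conformationally defined trans-fused mono-enone: it sets out from 16 and comes back at 21. 16 would be hydrogenated (H2, Pd/C) to the trans-fused 8-methyl ketone F9. Thermodynamic silylation (Me3SiCl, NaI, Et3N, MeCN) toward the more substituted side would give the C7=C8 trimethylsilyl enol ether F10. Pd(OAc)2 would give the C8=C9 enone F11, and OsO4/NMO would then deliver 21.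

**Step 13.** What may go wrong is hydrogen delivery to the β face (cis fusion) or hydrogenolysis of the allylic C4–O bond on the metal surface. The fallback replaces steric approach control by hydroxyl-directed delivery: it sets out from 20 and comes back at 21. The homogeneous catalyst [Ir(cod)(PCy3)(py)]PF6 under H2 in CH2Cl2 would bind the α-oriented C8 hydroxyl and transfer hydrogen to the α face of C5=C6; no new compound is made.

**Step 19.** What may go wrong is enolisation toward C5 followed by loss of the C6 silyloxy group or epimerisation at C5, and β-hydride reduction of the ketone by the branched reagent. The fallback installs the three carbons as an sp2 nucleophile and saturates afterwards: it sets out from 26 and comes back at 28. Isopropenylmagnesium bromide with CeCl3 would give the 4α-isopropenyl carbinol F12, and hydrogenation of the 1,1-disubstituted alkene (H2, Pd/C) would give 28.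

**Step 22.** What may go wrong is acid-promoted loss of water from the tertiary C4 carbinol, or capture of released formaldehyde by the cis-diol. The fallback separates the two unmaskings and makes the phenol release neutral: it sets out from 29 and comes back at 32. 29 would be esterified with 4-(benzyloxy)benzoic acid (EDC·HCl, DMAP) to the benzyl-protected ester F13. Hydrogenolysis (H2, Pd/C) would give the phenol acetonide F14, and aqueous acetic acid would then hydrolyse the acetonide to 32.

## Further compounds

F1 | step 8 | (3R)-1-[1-(tert-butyldimethylsilyloxy)cyclopropyl]-6-methylhept-6-en-1-yn-3-ol | C=C(C)CC[C@@H](O)C#CC1(O[Si](C)(C)C(C)(C)C)CC1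
F2 | step 8 | (3R,1E)-1-[1-(tert-butyldimethylsilyloxy)cyclopropyl]-6-methylhepta-1,6-dien-3-ol | C=C(C)CC[C@@H](O)/C=C/C1(O[Si](C)(C)C(C)(C)C)CC1
F3 | step 8 | (E)-1-(tert-butyldimethylsilyloxy)-1-[(3R)-6-methyl-3-(triethylsilyloxy)hepta-1,6-dien-1-yl]cyclopropane | C=C(C)CC[C@@H](O[Si](CC)(CC)CC)/C=C/C1(O[Si](C)(C)C(C)(C)C)CC1
F4 | step 8 | 7-(tert-butyldimethylsilyloxy)-1β-methyl-4α-(triethylsilyloxy)-5βH-bicyclo[5.3.0]dec-6-ene | CC[Si](CC)(CC)O[C@@H]1CC[C@]2(C)CCCC(O[Si](C)(C)C(C)(C)C)=C[C@@H]21
F5 | step 8 | 1β-methyl-4α-(triethylsilyloxy)bicyclo[5.3.0]dec-5-en-7-one | CC[Si](CC)(CC)O[C@@H]1CC[C@]2(C)CCCC(=O)C=C21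
F6 | step 8 | 4α-hydroxy-1β-methylbicyclo[5.3.0]dec-5-en-7-one | O[C@@H]1CC[C@]2(C)CCCC(=O)C=C21
F7 | step 8 | 1β-methyl-7-oxobicyclo[5.3.0]dec-5-en-4β-yl 4-nitrobenzoate | O=C(O[C@H]1CC[C@]2(C)CCCC(=O)C=C21)c1ccc(cc1)[N+](=O)[O-]
F8 | step 8 | 4β-hydroxy-1β-methylbicyclo[5.3.0]dec-5-en-7-one | O[C@H]1CC[C@]2(C)CCCC(=O)C=C21
F9 | step 12 | 1β,8-dimethyl-4β-(triethylsilyloxy)-5αH-bicyclo[5.3.0]decan-7-one (C8 epimers) | CC[Si](CC)(CC)O[C@H]1CC[C@]2(C)CCC(C)C(=O)C[C@H]21
F10 | step 12 | 1β,8-dimethyl-4β-(triethylsilyloxy)-7-(trimethylsilyloxy)-5αH-bicyclo[5.3.0]dec-7-ene | CC[Si](CC)(CC)O[C@H]1CC[C@]2(C)CCC(C)=C(O[Si](C)(C)C)C[C@H]21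
F11 | step 12 | 1β,8-dimethyl-4β-(triethylsilyloxy)-5αH-bicyclo[5.3.0]dec-8-en-7-one | CC[Si](CC)(CC)O[C@H]1CC[C@]2(C)CC=C(C)C(=O)C[C@H]21
F0 | step 13 | none | none
F12 | step 19 | 6α-(tert-butyldimethylsilyloxy)-4β-hydroxy-4α-isopropenyl-8α,9α-(isopropylidenedioxy)-1β,8β-dimethyl-5αH-bicyclo[5.3.0]decan-7-one | CC(=C)[C@]1(O)CC[C@]2(C)C[C@@H]3OC(C)(C)O[C@]3(C)C(=O)[C@H](O[Si](C)(C)C(C)(C)C)[C@H]21
F13 | step 22 | 4β-hydroxy-4α-isopropyl-8α,9α-(isopropylidenedioxy)-1β,8β-dimethyl-7-oxo-5αH-bicyclo[5.3.0]decan-6α-yl 4-(benzyloxy)benzoate | CC(C)[C@]1(O)CC[C@]2(C)C[C@@H]3OC(C)(C)O[C@]3(C)C(=O)[C@H](OC(=O)c4ccc(OCc5ccccc5)cc4)[C@H]21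
F14 | step 22 | 4β-hydroxy-4α-isopropyl-8α,9α-(isopropylidenedioxy)-1β,8β-dimethyl-7-oxo-5αH-bicyclo[5.3.0]decan-6α-yl 4-hydroxybenzoate | CC(C)[C@]1(O)CC[C@]2(C)C[C@@H]3OC(C)(C)O[C@]3(C)C(=O)[C@H](OC(=O)c4ccc(O)cc4)[C@H]21
A1 | alternative 1 | cis-fused bicyclic enedione (C4 and C7 ketones, C9=C10 alkene, angular methyl on C1) | O=C1CC[C@]2(C)C=CC(=O)C[C@H]12
A2 | alternative 1 | 3-(1-methyl-4-oxocyclohexa-2,5-dien-1-yl)propanal | CC1(CCC=O)C=CC(=O)C=C1
A3 | alternative 2 | bicyclic diene ester with C4 ketal, quaternary C1, C5=C6 and C8=C9 | COC(=O)C1=CC[C@@]2(C)CCC3(OCCO3)C2=CC1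
A4 | alternative 2 | methyl 2-diazobut-3-enoate | COC(=O)C(=[N+]=[N-])C=C
A5 | alternative 2 | 6-ethenyl-7-methyl-1,4-dioxaspiro[4.4]non-6-ene | C=CC1=C(C)CCC12OCCO2
A6 | alternative 3 | aldol adduct: cyclopentanone with C1 methyl, acetal arm and dithiane-bearing C6 carbinol | O=C1CC[C@](C)(CC(OC)OC)[C@H]1[C@@H](O)C2(CC)SCCCS2
A7 | alternative 3 | 3-(2,2-dimethoxyethyl)cyclopent-2-en-1-one | O=C1CCC(CC(OC)OC)=C1
A8 | alternative 3 | 2-ethyl-1,3-dithiane-2-carbaldehyde | CCC1(C=O)SCCCS1
A9 | alternative 3 | methylmagnesium bromide | C[Mg]Br
A10 | alternative 3 | Cu(OTf)2 | [Cu+2].[O-]S(=O)(=O)C(F)(F)F.[O-]S(=O)(=O)C(F)(F)F
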